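The route rests on building the hexasubstituted benzene ring of the 2H-chromene (C4a, C5, C6, C7, C8, C8a) from a C4 and a C2 fragment, instead of differentiating a phloroglucinol. One thermal pericyclic cascade joins racemic 3-methoxy-4-prenylcyclobut-2-enone to (triisopropylsilyloxy)ethyne and forms C8a–C4a and C5–C6. The resulting phenol already has three distinct oxygens: free OH at C8a, OTIPS at C5 and OMe at C7, with prenyl on C8. The step exploits the 1,3,5-trioxygenated A ring and its C8 prenyl group flanked by two oxygens. The free OH then carries the dimethylpyran onto C4a, and the last aromatic C–H, C6, takes the aryl diketone.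

Key step: step 5

Remark on the chemistry: the target has no stereocentre and no stereogenic double bond, so it is a single achiral compound and no enantioselective step is needed. The only stereocentre in an isolated intermediate (C4 of 7) is erased in step 5, so 7 is used as the racemate.

Step 1
Reactants: 1 2-chloro-1,1-dimethoxyethane
Product: 3 methoxyethyne, via sodium methoxyacetylide 2 (not isolated)
Conditions: NaNH2 (3.1 equiv), liq. NH3, −33 °C; NH3 evaporated; sat. aq. NaCl, −70 °C → rt, distilled into a −78 °C trap, stored as a cold Et2O solution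
Reagents that add atoms: none
Why: Double β-elimination of a chloroacetal with amide base (loss of MeOH, then of HCl) followed by deprotonation is the classical synthesis of 1-alkoxyalkynes, and cold aqueous protonation of acetylide 2 releases the low-boiling alkyne.

Step 2
Reactants: 4 5-methylhex-4-enoic acid
Product: 5 5-methylhex-4-enoyl chloride
Conditions: (COCl)2 (1.2 equiv), DMF (cat.), CH2Cl2, 0 °C → rt; distilled
Reagents that add atoms: oxalyl chloride, ClC(=O)C(=O)Cl
Why: Acid chloride formation through the catalytic Vilsmeier chloroiminium salt runs at or below room temperature, where the trisubstituted alkene is not attacked by the HCl that escapes as gas.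

Step 3
Reactants: 5 5-methylhex-4-enoyl chloride; 3 methoxyethyne
Product: 7 (±)-3-methoxy-4-(3-methylbut-2-en-1-yl)cyclobut-2-en-1-one, via prenylketene 6 (not isolated)
Conditions: 3 (3 equiv), Et3N (1.3 equiv), Et2O, 0 °C, slow addition of 5; then rt, closed flask; neutral work-up, Et3N-deactivated SiO2
Reagents that add atoms: none
Why: Dehydrochlorination gives aldoketene 6, which is trapped in a ketene–ynol ether [2+2] cycloaddition whose polarity (alkyne CH carbon to ketene C=O carbon) puts the ketene substituent on C4 next to C3–OMe, so prenyl is installed without a C4 enolate of a cyclobutenone (an antiaromatic oxidocyclobutadiene), the same barrier keeps 7 from tautomerising to its 2-prenyl isomer, and the new C4 stereocentre forms racemic and is erased in step 5.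

Step 4
Reactants: 8 acetylene
Product: 11 (triisopropylsilyloxy)ethyne, via lithium acetylide 9 (not isolated), via lithium ethynolate 10 (not isolated)
Conditions: 8 (excess, acetone-free), n-BuLi, THF, −78 °C; t-BuOOLi (from t-BuOOH in decane + LiHMDS, THF, −78 °C), −78 → −10 °C under C2H2; TIPSOTf, −78 → 0 °C; pentane/H2O
Reagents that add atoms: tert-butyl hydroperoxide, CC(C)(C)OO; triisopropylsilyl trifluoromethanesulfonate, CC(C)[Si](C(C)C)(C(C)C)OS(=O)(=O)C(F)(F)F
Why: Electrophilic oxygenation of a lithium acetylide by lithium tert-butyl peroxide (SN2 at oxygen) gives the ynolate, which the hard, bulky silyl triflate captures on oxygen as in the standard siloxyalkyne synthesis, and acetylide made from acetylene and n-BuLi under excess acetylene, rather than a primary-diamine-stabilised complex, leaves no nucleophilic NH2 group to consume the triflate and holds back disproportionation to dilithium acetylide.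

Step 5
Reactants: 7 (±)-3-methoxy-4-(3-methylbut-2-en-1-yl)cyclobut-2-en-1-one; 11 (triisopropylsilyloxy)ethyne
Product: 16 3-methoxy-2-(3-methylbut-2-en-1-yl)-5-(triisopropylsilyloxy)phenol, via vinylketene 12 (not isolated), via 4-alkenylcyclobutenone 13 (not isolated), via dienylketene 14 (not isolated), via cyclohexadienone 15 (not isolated)
Conditions: 11 (2 equiv), toluene, 110 °C, sealed tube, Ar
Reagents that add atoms: none
Why: Heat opens 7 in a reversible conrotatory 4π electrocyclic reaction, the C4 side chain rotating outward, to vinylketene 12, whose carbonyl carbon is attacked by the nucleophilic CH terminus of ynol ether 11, so the [2+2] cycloaddition gives 4-alkenylcyclobutenone 13 and makes C8a–C4a and C5–C6. A second reversible 4π opening gives dienylketene 14, and the isomer with the alkenyl group turned inward closes the six-membered ring by disrotatory 6π electrocyclisation (C8a–C8 is re-formed) to dienone 15, which enolises irreversibly to phenol 16. The closest known reaction type is the Danheiser benzannulation of cyclobutenones with trialkylsilyloxyalkynes, the established entry to resorcinol monosilyl ethers. No stereocentre is created, and the racemic C4 of 7 ends as the planar carbon C8. The step needs head-to-tail regiochemistry in the ketene–alkyne union, which the oxygen-induced polarisation of 11 secures, and it needs the alkyne to outrun capture of 12 and 14 by phenol already formed, which an excess of 11 secures. The positions of OMe and prenyl are not subject to selectivity, since C3 and C4 of 7 are carried over as the adjacent carbons C7 and C8.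

Step 6
Reactants: 16 3-methoxy-2-(3-methylbut-2-en-1-yl)-5-(triisopropylsilyloxy)phenol; 17 3-chloro-3-methylbut-1-yne
Product: 18 {3-methoxy-5-[(2-methylbut-3-yn-2-yl)oxy]-4-(3-methylbut-2-en-1-yl)phenoxy}triisopropylsilane
Conditions: 17 (1.5 equiv), DBU, CuCl2·2H2O (1 mol %), MeCN, 0 °C → rt, N2
Reagents that add atoms: none
Why: Copper-catalysed O-propargylation of a phenol by a tertiary propargylic chloride tolerates an ortho substituent, and 16 offers a single free OH, so the ether can form only on the C8a oxygen.

Step 7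
Reactants: 18 {3-methoxy-5-[(2-methylbut-3-yn-2-yl)oxy]-4-(3-methylbut-2-en-1-yl)phenoxy}triisopropylsilane
Product: 22 {[7-methoxy-2,2-dimethyl-8-(3-methylbut-2-en-1-yl)-2H-chromen-5-yl]oxy}triisopropylsilane, via allenyl dienone 19 (not isolated), via allenylphenol 20 (not isolated), via o-quinone methide 21 (not isolated)
Conditions: xylenes, 140 °C, Ar
Reagents that add atoms: none
Why: The aromatic propargyl Claisen rearrangement is productive only towards C4a because the other ortho carbon, C8, carries prenyl, after which enolisation (20), 1,5-hydrogen shift (21) and oxa-6π electrocyclisation close the 2,2-dimethyl-2H-pyran ring without creating a stereocentre.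

Step 8
Reactants: 22 {[7-methoxy-2,2-dimethyl-8-(3-methylbut-2-en-1-yl)-2H-chromen-5-yl]oxy}triisopropylsilane
Product: 24 7-methoxy-5-(methoxymethoxy)-2,2-dimethyl-8-(3-methylbut-2-en-1-yl)-2H-chromene, via chromen-5-ol 23 (not isolated)
Conditions: TBAF (1.05 equiv), THF, 0 °C; then i-Pr2NEt, MOMCl (2.5 equiv), 0 °C → rt
Reagents that add atoms: chloromethyl methyl ether, COCCl
Why: Fluoride cleavage of the aryl silyl ether and Williamson-type alkylation of the resulting phenoxide in the same flask replace a bulky, non-directing group by a strong ortho-director that acid removes later.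

Step 9
Reactants: 24 7-methoxy-5-(methoxymethoxy)-2,2-dimethyl-8-(3-methylbut-2-en-1-yl)-2H-chromene; 25 1,4-dimethylpiperazine-2,3-dione; 26 1-bromo-4-(methoxymethoxy)benzene
Product: 31 1-[7-methoxy-5-(methoxymethoxy)-2,2-dimethyl-8-(3-methylbut-2-en-1-yl)-2H-chromen-6-yl]-2-[4-(methoxymethoxy)phenyl]ethane-1,2-dione, via 6-lithiochromene 27 (not isolated), via mono-adduct 28 (not isolated), via 4-(methoxymethoxy)phenyllithium 29 (not isolated), via bis-adduct 30 (not isolated)
Conditions: 24, n-BuLi (1.1 equiv), THF, −20 → 0 °C; 25 (1.1 equiv), −78 → 0 °C; 29 (1.6 equiv, from 26 + n-BuLi, THF, −78 °C, second flask), −78 °C → rt; 1 M HCl, 0 °C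
Reagents that add atoms: none
Why: Directed ortho-metalation removes the only aromatic hydrogen, C6–H between OMOM and OMe, and the known unsymmetrical α-dione synthesis by successive addition of two organolithiums to 1,4-dimethylpiperazine-2,3-dione passes through the stable tetrahedral adducts 28 and 30 (their stereocentres are uncontrolled and vanish), which release the two ketones only on acidic work-up, so over-addition is excluded.

Step 10
Reactants: 31 1-[7-methoxy-5-(methoxymethoxy)-2,2-dimethyl-8-(3-methylbut-2-en-1-yl)-2H-chromen-6-yl]-2-[4-(methoxymethoxy)phenyl]ethane-1,2-dione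
Product: 32 1-[5-hydroxy-7-methoxy-2,2-dimethyl-8-(3-methylbut-2-en-1-yl)-2H-chromen-6-yl]-2-(4-hydroxyphenyl)ethane-1,2-dione (CNP0184805.0)
Conditions: 3 M aq. HCl (cat.), MeOH, 45 °C
Reagents that add atoms: none
Why: Acid-catalysed transacetalisation with methanol cleaves both aryl MOM ethers, the one at C5 being assisted by the neighbouring ketone, while the C8 prenyl group has no free ortho hydroxyl (OMe and the pyran oxygen flank it) and so cannot close to a chroman.

Compound list
1 | 2-chloro-1,1-dimethoxyethane | COC(CCl)OC | starting material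
2 | sodium methoxyacetylide | COC#[C-].[Na+] | intermediate
3 | methoxyethyne | COC#C | intermediate
4 | 5-methylhex-4-enoic acid | CC(C)=CCCC(=O)O | starting material
5 | 5-methylhex-4-enoyl chloride | CC(C)=CCCC(=O)Cl | intermediate
6 | prenylketene (5-methylhexa-1,4-dien-1-one) | CC(C)=CCC=C=O | intermediate
7 | (±)-3-methoxy-4-(3-methylbut-2-en-1-yl)cyclobut-2-en-1-one (racemic) | COC1=CC(=O)C1CC=C(C)C | intermediate
8 | acetylene | C#C | starting material
9 | lithium acetylide | [Li]C#C | intermediate
10 | lithium ethynolate | [Li+].[O-]C#C | intermediate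
11 | (triisopropylsilyloxy)ethyne | C#CO[Si](C(C)C)(C(C)C)C(C)C | intermediate
12 | (3Z)-3-methoxy-7-methylocta-1,3,6-trien-1-one (vinylketene) | O=C=C/C(OC)=C/CC=C(C)C | intermediate
13 | (±)-4-[(1Z)-1-methoxy-5-methylhexa-1,4-dien-1-yl]-3-(triisopropylsilyloxy)cyclobut-2-en-1-one (racemic) | O=C1C=C(O[Si](C(C)C)(C(C)C)C(C)C)C1/C(OC)=C/CC=C(C)C | intermediate
14 | (3E,5Z)-5-methoxy-9-methyl-3-(triisopropylsilyloxy)deca-1,3,5,8-tetraen-1-one (dienylketene) | O=C=C/C(O[Si](C(C)C)(C(C)C)C(C)C)=C\C(OC)=C\CC=C(C)C | intermediate
15 | (±)-5-methoxy-6-(3-methylbut-2-en-1-yl)-3-(triisopropylsilyloxy)cyclohexa-2,4-dien-1-one (racemic) | O=C1C=C(O[Si](C(C)C)(C(C)C)C(C)C)C=C(OC)C1CC=C(C)C | intermediate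
16 | 3-methoxy-2-(3-methylbut-2-en-1-yl)-5-(triisopropylsilyloxy)phenol | COc1cc(O[Si](C(C)C)(C(C)C)C(C)C)cc(O)c1CC=C(C)C | intermediate
17 | 3-chloro-3-methylbut-1-yne | CC(C)(Cl)C#C | starting material
18 | {3-methoxy-5-[(2-methylbut-3-yn-2-yl)oxy]-4-(3-methylbut-2-en-1-yl)phenoxy}triisopropylsilane | COc1cc(O[Si](C(C)C)(C(C)C)C(C)C)cc(OC(C)(C)C#C)c1CC=C(C)C | intermediate
19 | (±)-3-methoxy-6-(3-methylbuta-1,2-dien-1-yl)-2-(3-methylbut-2-en-1-yl)-5-(triisopropylsilyloxy)cyclohexa-2,4-dien-1-one (racemic) | O=C1C(CC=C(C)C)=C(OC)C=C(O[Si](C(C)C)(C(C)C)C(C)C)C1C=C=C(C)C | intermediate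
20 | 3-methoxy-6-(3-methylbuta-1,2-dien-1-yl)-2-(3-methylbut-2-en-1-yl)-5-(triisopropylsilyloxy)phenol | COc1cc(O[Si](C(C)C)(C(C)C)C(C)C)c(C=C=C(C)C)c(O)c1CC=C(C)C | intermediate
21 | (6Z)-3-methoxy-2-(3-methylbut-2-en-1-yl)-6-(3-methylbut-2-en-1-ylidene)-5-(triisopropylsilyloxy)cyclohexa-2,4-dien-1-one (o-quinone methide) | CC(C)=C/C=C1\C(=O)C(CC=C(C)C)=C(OC)C=C1O[Si](C(C)C)(C(C)C)C(C)C | intermediate
22 | {[7-methoxy-2,2-dimethyl-8-(3-methylbut-2-en-1-yl)-2H-chromen-5-yl]oxy}triisopropylsilane | COc1cc(O[Si](C(C)C)(C(C)C)C(C)C)c2C=CC(C)(C)Oc2c1CC=C(C)C | intermediate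
23 | 7-methoxy-2,2-dimethyl-8-(3-methylbut-2-en-1-yl)-2H-chromen-5-ol (in the flask as its Bu4N+ phenoxide) | COc1cc(O)c2C=CC(C)(C)Oc2c1CC=C(C)C | intermediate
24 | 7-methoxy-5-(methoxymethoxy)-2,2-dimethyl-8-(3-methylbut-2-en-1-yl)-2H-chromene | COCOc1cc(OC)c(CC=C(C)C)c2OC(C)(C)C=Cc12 | intermediate
25 | 1,4-dimethylpiperazine-2,3-dione | CN1CCN(C)C(=O)C1=O | starting material
26 | 1-bromo-4-(methoxymethoxy)benzene | COCOc1ccc(Br)cc1 | starting material
27 | 6-lithio-7-methoxy-5-(methoxymethoxy)-2,2-dimethyl-8-(3-methylbut-2-en-1-yl)-2H-chromene | [Li]c1c(OC)c(CC=C(C)C)c2OC(C)(C)C=Cc2c1OCOC | intermediate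
28 | lithium 2-(chromen-6-yl)-1,4-dimethyl-3-oxopiperazin-2-olate (racemic mono-adduct) | [Li+].[O-]C3(N(C)CCN(C)C3=O)c1c(OC)c(CC=C(C)C)c2OC(C)(C)C=Cc2c1OCOC | intermediate
29 | 4-(methoxymethoxy)phenyllithium | [Li]c1ccc(OCOC)cc1 | intermediate
30 | dilithium 2-(chromen-6-yl)-3-[4-(methoxymethoxy)phenyl]-1,4-dimethylpiperazine-2,3-diolate (diastereomer mixture, bis-adduct) | [Li+].[Li+].[O-]C3(N(C)CCN(C)C3([O-])c4ccc(OCOC)cc4)c1c(OC)c(CC=C(C)C)c2OC(C)(C)C=Cc2c1OCOC | intermediate
31 | 1-[7-methoxy-5-(methoxymethoxy)-2,2-dimethyl-8-(3-methylbut-2-en-1-yl)-2H-chromen-6-yl]-2-[4-(methoxymethoxy)phenyl]ethane-1,2-dione | COCOc1ccc(cc1)C(=O)C(=O)c1c(OC)c(CC=C(C)C)c2OC(C)(C)C=Cc2c1OCOC | intermediate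
32 | 1-[5-hydroxy-7-methoxy-2,2-dimethyl-8-(3-methylbut-2-en-1-yl)-2H-chromen-6-yl]-2-(4-hydroxyphenyl)ethane-1,2-dione (achiral) | COc1c(CC=C(C)C)c2c(c(O)c1C(=O)C(=O)c1ccc(O)cc1)C=CC(C)(C)O2 | target

Total step count: 10
Longest linear sequence: 8 steps (step 1 or step 2, then steps 3, 5, 6, 7, 8, 9 and 10)

Steps most likely to fail

Step 5. The donor-substituted cyclobutenone may open sluggishly. The unhindered terminal ynol ether may rearrange or oligomerise at the temperature required. The phenol already formed may also intercept the ketenes by O-acylation, so the cascade could stall.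

The fallback buys the arene instead of building it. It sets out from 17 and comes back at 23.
- Commercial 5-methoxyresorcinol (COc1cc(O)cc(O)c1) is mono-O-alkylated with 17 under the conditions of step 6, giving 3-methoxy-5-[(2-methylbut-3-yn-2-yl)oxy]phenol F1.
- Heating as in step 7 gives 7-methoxy-2,2-dimethyl-2H-chromen-5-ol F2, which has to be separated from its regioisomer.
- O-Prenylation (prenyl bromide, K2CO3, acetone) gives 7-methoxy-2,2-dimethyl-5-[(3-methylbut-2-en-1-yl)oxy]-2H-chromene F3.
- A para-Claisen–Cope sequence (Eu(fod)3 cat., or N,N-diethylaniline with heat) then moves the prenyl group by two consecutive [3,3] shifts, over C6 to C8.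
- This gives chromen-5-ol 23, isolated here as the free phenol, which enters the second stage of step 8 (i-Pr2NEt, MOMCl) on the way to 24.

Step 4. Monolithium acetylide may disproportionate before oxygen transfer is complete. The sterically unprotected carbon terminus of ynolate 10 may also be silylated in competition with oxygen.

The fallback blocks the carbon terminus. It sets out from 9 and comes back at 11.
- Quenching 9 with Me3SiCl gives ethynyltrimethylsilane F4, which is also commercially available.
- n-BuLi gives lithium (trimethylsilyl)acetylide F5, which cannot disproportionate.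
- Oxygenation with t-BuOOLi gives lithium 2-(trimethylsilyl)ethynolate F6.
- TIPSOTf, directed to oxygen by the C-silyl group, gives trimethyl{[(triisopropylsilyl)oxy]ethynyl}silane F7.
- Protodesilylation of the C–SiMe3 bond (K2CO3, MeOH, 0 °C), which spares the hindered O–Si bond, returns to 11.

Step 9. The di-ortho-substituted aryllithium may add slowly to the diamide. The first tetrahedral adduct may collapse before the second addition, and aryl scrambling may lead to symmetrical diones.

The fallback replaces the diamide linchpin by an organocopper acylation. It sets out from 26 and 24 and comes back at 31.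
- Aryllithium 29 (from 26) is added to excess diethyl oxalate (THF, −78 °C), giving ethyl 2-[4-(methoxymethoxy)phenyl]-2-oxoacetate F8.
- LiOH (THF/H2O) gives lithium 2-[4-(methoxymethoxy)phenyl]-2-oxoacetate F9.
- The dried salt is treated with oxalyl chloride (cat. DMF, CH2Cl2, 0 °C). No HCl is formed, so the MOM ether is kept, and the product is 2-[4-(methoxymethoxy)phenyl]-2-oxoacetyl chloride F10.
- Aryllithium 27 (from 24) is transmetalated with CuBr·SMe2/LiBr (THF, −78 → −40 °C) to the 6-chromenylcopper reagent F11.
- F11 is acylated by F10 at the acid chloride carbon only, since organocopper reagents do not add to ketones, and this gives 31.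

Further compounds
F1 | step 5 | 3-methoxy-5-[(2-methylbut-3-yn-2-yl)oxy]phenol | COc1cc(O)cc(OC(C)(C)C#C)c1
F2 | step 5 | 7-methoxy-2,2-dimethyl-2H-chromen-5-ol | COc1cc(O)c2C=CC(C)(C)Oc2c1
F3 | step 5 | 7-methoxy-2,2-dimethyl-5-[(3-methylbut-2-en-1-yl)oxy]-2H-chromene | COc1cc(OCC=C(C)C)c2C=CC(C)(C)Oc2c1
F4 | step 4 | ethynyltrimethylsilane | C#C[Si](C)(C)C
F5 | step 4 | lithium (trimethylsilyl)acetylide | [Li]C#C[Si](C)(C)C
F6 | step 4 | lithium 2-(trimethylsilyl)ethynolate | [Li+].[O-]C#C[Si](C)(C)C
F7 | step 4 | trimethyl{[(triisopropylsilyl)oxy]ethynyl}silane | C[Si](C)(C)C#CO[Si](C(C)C)(C(C)C)C(C)C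
F8 | step 9 | ethyl 2-[4-(methoxymethoxy)phenyl]-2-oxoacetate | CCOC(=O)C(=O)c1ccc(OCOC)cc1
F9 | step 9 | lithium 2-[4-(methoxymethoxy)phenyl]-2-oxoacetate | [Li+].[O-]C(=O)C(=O)c1ccc(OCOC)cc1
F10 | step 9 | 2-[4-(methoxymethoxy)phenyl]-2-oxoacetyl chloride | COCOc1ccc(cc1)C(=O)C(=O)Cl
F11 | step 9 | [7-methoxy-5-(methoxymethoxy)-2,2-dimethyl-8-(3-methylbut-2-en-1-yl)-2H-chromen-6-yl]copper | [Cu]c1c(OC)c(CC=C(C)C)c2OC(C)(C)C=Cc2c1OCOC
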